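**Plan**

1. Retrosynthesis: remove the C8 acetate, the C9 (R)-2-methylglycidate and the 4,5-epoxide, then cut the lactone bonds O–C6 and C11–C7 together. That leaves 2-bromoacrylic acid and an all-cis cyclodeca-1,5,7-triene, which is opened at C6=C7 (metathesis), C10–C14 (carbonylation) and C9–C10 (alkynylation).
2. Enabling feature: C6, the lactone carbinol carbon, sits between C7 and the C4–C5 oxirane. Read as an alkene, the oxirane makes C4=C5–C6=C7 a conjugated diene inside the ten-membered ring, so a vinyl-Pd/π-allyl annulation can add C11 to C7 and the carboxylate oxygen to C6 and leave C4=C5 where the epoxide is needed.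
3. The cis-fused lactone and the cis (C3/C6) oxirane both read back to Z olefins, i.e. to the (4Z,6Z) ring diene that a ten-membered ring prefers.
4. Forward: dienyne from neryl acetate (5 steps) and aldehyde from (S)-but-3-ene-1,2-diol (3 steps) are joined at C9–C10; then syn-hydrostannation/iodination, methoxycarbonylation, ring-closing metathesis, lactone annulation, C9 ester, C8 acetate, epoxide.
5. Stereochemistry: C8 from the chiral pool; C9 by chelation-controlled alkynylzinc addition; C7 and C6 in the key step under control of C8/C9; C4/C5 by substrate-controlled epoxidation; the glycidate centre from (S)-2-methylglycidol. Olefin geometry: C4=C5 from nerol, C1=C10 from syn-hydrostannation, C6=C7 from ring size.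

Key step: step 13

Remark: ring positions follow germacrane numbering (C1–C10 ring, C11–C13 lactone carbons, C14 ester carbon, C15 methyl); neryl acetate, (S)-but-3-ene-1,2-diol, 2-bromoacrylic acid and (S)-2-methylglycidol are taken as commercial.

**Route**

Step 1
Reactants: 1 neryl acetate
Product: 2 6,7-epoxyneryl acetate (racemic at the oxirane carbon)
Conditions: mCPBA (1.0 equiv), CH2Cl2, 0 °C
Reagents that add atoms: mCPBA, OOC(=O)c1cccc(Cl)c1
Why: Prilezhaev epoxidation should pick the remote trisubstituted 6,7-alkene, which is more electron-rich than the 2,3-alkene next to the allylic acetate; the racemic oxirane centre is destroyed in step 2.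

Step 2
Reactants: 2 6,7-epoxyneryl acetate
Product: 4 (2Z)-3-methyl-6-oxohex-2-en-1-yl acetate, via glycol 3 (not isolated)
Conditions: H5IO6, THF/H2O, 0 °C
Reagents that add atoms: none
Why: Periodic acid hydrolyses the epoxide and cleaves the glycol (Malaprade cleavage) to the aldehyde and acetone, leaving the Z allylic acetate untouched.

Step 3
Reactants: 4 (2Z)-3-methyl-6-oxohex-2-en-1-yl acetate
Product: 6 (2Z)-3-methylhept-2-en-6-yn-1-ol, via alkynyl acetate 5 (not isolated)
Conditions: dimethyl (1-diazo-2-oxopropyl)phosphonate, K2CO3, MeOH, 0 °C to rt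
Reagents that add atoms: Ohira–Bestmann reagent, COP(=O)(OC)C(=[N+]=[N-])C(C)=O
Why: Seyferth–Gilbert homologation (Ohira–Bestmann variant) converts the aldehyde into the terminal alkyne, and the same K2CO3/MeOH methanolyses the allylic acetate.

Step 4
Reactants: 6 (2Z)-3-methylhept-2-en-6-yn-1-ol
Product: 7 (2Z)-3-methylhept-2-en-6-ynal
Conditions: MnO2, CH2Cl2, rt
Reagents that add atoms: none
Why: MnO2 oxidises the allylic alcohol chemoselectively without acid or base, so the Z (neral-type) enal geometry should be kept.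

Step 5
Reactants: 7 (2Z)-3-methylhept-2-en-6-ynal
Product: 8 (5Z)-5-methylocta-5,7-dien-1-yne
Conditions: Ph3PCH3Br, KHMDS, THF, −78 to 0 °C (product kept in solution, volatile)
Reagents that add atoms: methyltriphenylphosphonium bromide, C[P+](c1ccccc1)(c1ccccc1)c1ccccc1.[Br-]
Why: Wittig methylenation with the non-stabilised ylide at low temperature should give the terminal (Z)-1,3-diene without deprotonating the alkyne.

Step 6
Reactants: 9 (2S)-but-3-ene-1,2-diol
Product: 10 (4S)-2-(4-methoxyphenyl)-4-vinyl-1,3-dioxolane (epimer mixture at the acetal carbon)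
Conditions: 4-MeOC6H4CH(OMe)2, PPTS (cat.), CH2Cl2, rt
Reagents that add atoms: 4-methoxybenzaldehyde dimethyl acetal, COC(OC)c1ccc(OC)cc1
Why: Acid-catalysed transacetalisation forms the five-membered p-methoxybenzylidene acetal; the acetal epimers are inconsequential.

Step 7
Reactants: 10 (4S)-2-(4-methoxyphenyl)-4-vinyl-1,3-dioxolane
Product: 11 (2S)-2-[(4-methoxybenzyl)oxy]but-3-en-1-ol
Conditions: DIBAL-H, CH2Cl2, −78 to 0 °C
Reagents that add atoms: none
Why: Regioselective reductive acetal opening: DIBAL-H coordinates the less hindered primary oxygen and leaves the PMB group on the secondary oxygen.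

Step 8
Reactants: 11 (2S)-2-[(4-methoxybenzyl)oxy]but-3-en-1-ol
Product: 12 (2S)-2-[(4-methoxybenzyl)oxy]but-3-enal
Conditions: Dess–Martin periodinane, CH2Cl2, 0 °C; used crude at once
Reagents that add atoms: none
Why: Dess–Martin oxidation under non-basic conditions gives the α-alkoxy β,γ-unsaturated aldehyde, which is used immediately to avoid epimerisation or conjugation.

Step 9
Reactants: 8 (5Z)-5-methylocta-5,7-dien-1-yne; 12 (2S)-2-[(4-methoxybenzyl)oxy]but-3-enal
Product: 15 (3Z,9S,10S)-10-[(4-methoxybenzyl)oxy]-4-methyldodeca-1,3,11-trien-7-yn-9-ol, via lithium acetylide 13 (not isolated), via alkynylzinc bromide 14 (not isolated)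
Conditions: n-BuLi, Et2O, −78 °C; ZnBr2, 0 °C; then 12, −78 to 0 °C
Reagents that add atoms: none
Why: Alkynylzinc addition under Cram-chelate control (Zn bridges C=O and the α-OPMB oxygen, attack past H rather than vinyl) forms C9–C10 and should set the 8,9-syn (threo) relationship, i.e. 9S.

Step 10
Reactants: 15 (3Z,9S,10S)-10-[(4-methoxybenzyl)oxy]-4-methyldodeca-1,3,11-trien-7-yn-9-ol
Product: 17 (3Z,7E,9R,10S)-8-iodo-10-[(4-methoxybenzyl)oxy]-4-methyldodeca-1,3,7,11-tetraen-9-ol, via vinylstannane 16 (not isolated)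
Conditions: Bu3SnH, PdCl2(PPh3)2 (cat.), THF, 0 °C; then I2, CH2Cl2, 0 °C
Reagents that add atoms: iodine, II
Why: Pd-catalysed syn-hydrostannation should place tin on the alkyne carbon next to the free carbinol (proximal selectivity of propargylic alcohols) and H on C1, so C9 and C2 end up cis; iododestannylation retains geometry.

Step 11
Reactants: 17 (3Z,7E,9R,10S)-8-iodo-10-[(4-methoxybenzyl)oxy]-4-methyldodeca-1,3,7,11-tetraen-9-ol
Product: 18 methyl (2E,6Z)-2-{(1S,2S)-1-hydroxy-2-[(4-methoxybenzyl)oxy]but-3-en-1-yl}-6-methylnona-2,6,8-trienoate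
Conditions: Pd(PPh3)4 (cat.), CO (1 atm), Et3N, MeOH/DMF, 50 °C
Reagents that add atoms: carbon monoxide, [C-]#[O+]; methanol, CO
Why: Pd-catalysed methoxycarbonylation of the vinyl iodide (oxidative addition, CO insertion, methanolysis) installs the C14 ester with retention of olefin geometry.

Step 12
Reactants: 18 methyl (2E,6Z)-2-{(1S,2S)-1-hydroxy-2-[(4-methoxybenzyl)oxy]but-3-en-1-yl}-6-methylnona-2,6,8-trienoate
Product: 19 methyl (1E,5Z,7Z,9S,10S)-10-hydroxy-9-[(4-methoxybenzyl)oxy]-5-methylcyclodeca-1,5,7-triene-1-carboxylate (all three ring olefins cis within the ring)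
Conditions: Grubbs II (10 mol%), 1,4-benzoquinone (cat.), toluene, 1 mM, 80 °C
Reagents that add atoms: none
Why: Ring-closing metathesis between the diene terminus and the C7 vinyl group forms C6=C7; the ten-membered ring with two cis olefins already in place should enforce the cis geometry, and the trisubstituted C4=C5 and C1=C10 bonds should stay out.

Step 13
Reactants: 19 methyl (1E,5Z,7Z,9S,10S)-10-hydroxy-9-[(4-methoxybenzyl)oxy]-5-methylcyclodeca-1,5,7-triene-1-carboxylate; 20 2-bromoprop-2-enoic acid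
Product: 21 methyl (6S,7S,8S,9S)-9-hydroxy-8-[(4-methoxybenzyl)oxy]germacra-1(10),4,11(13)-trien-12,6-olid-14-oate (4Z, C9/C2 cis about C1=C10, H-6/H-7 cis)
Conditions: Pd(OAc)2 (10 mol%), PPh3 (20 mol%), Ag2CO3, toluene, 70 °C, slow addition of 20
Reagents that add atoms: none
Why: Proposed new method: oxidative addition of Pd(0) to the C–Br bond of 20 gives an α-carboxyvinyl-Pd(II) species that carbopalladates the less substituted terminus of the ring diene (C7 of C4=C5–C6=C7), forming C11–C7 and an η3-allyl over C6–C5–C4; the tethered carboxylate, held on palladium under halide-free conditions (Ag2CO3), then forms O–C6 by inner-sphere C–O reductive elimination and returns Pd(0). The closest known reaction type is the Larock heteroannulation of 1,3-dienes with o-iodobenzoic acids, o-iodophenols and hydroxy- or carboxy-substituted vinylic halides; an α-haloacrylic acid on a medium-ring triene has not been shown. The γ-lactone closes by attack at the proximal allyl terminus C6 (five-membered ring, favoured over seven-membered closure at the tertiary C4), which leaves C4=C5 cis in the ring. C7 is controlled by C8: A(1,3) strain keeps H-8 in the plane of the Z olefin, the PMB ether covers one face and the free C9 hydroxyl should guide the cationic vinyl-Pd to the other (hydroxyl-directed Heck precedent); C6 follows because carbon and oxygen arrive on the same face of the Z olefin, giving the cis-fused lactone as in Larock annulations of cyclic cis-dienes. The step needs site selectivity for C7 over the hindered, electron-poor C1=C10 enoate and the trisubstituted diene end (secured by sterics and electronics), and the carboxylate must beat the C9 hydroxyl at the allyl terminus (secured by its anionic, Pd-bound, five-ring-forming position).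

Step 14
Reactants: 22 (S)-2-methylglycidol
Product: 24 (2R)-2-methyloxirane-2-carboxylic acid, via epoxy aldehyde 23 (not isolated)
Conditions: RuCl3 (cat.), NaIO4, MeCN/EtOAc/H2O, 0 °C to rt
Reagents that add atoms: water, O
Why: Ru-catalysed (RuO4) oxidation of the primary alcohol through the aldehyde hydrate gives the glycidic acid without touching the oxirane; S alcohol becomes R acid only through the change in CIP priorities.

Step 15
Reactants: 21 lactone alcohol (as in step 13); 24 (2R)-2-methyloxirane-2-carboxylic acid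
Product: 26 the C9 (2R)-2-methyloxirane-2-carboxylate of 21 (6S,7S,8S,9S), via mixed anhydride 25 (not isolated)
Conditions: 2,4,6-trichlorobenzoyl chloride, Et3N, THF, 0 °C; then 21, DMAP, toluene, rt
Reagents that add atoms: none
Why: Yamaguchi esterification through the mixed anhydride acylates the only free hydroxyl (C9); no stereocentre is involved.

Step 16
Reactants: 26 C9 glycidate, C8 PMB ether
Product: 27 the C8 alcohol (6S,7R,8S,9S; same spatial arrangement, C7 descriptor changes by CIP only)
Conditions: DDQ, CH2Cl2/pH 7 buffer, 0 °C to rt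
Reagents that add atoms: none
Why: Oxidative PMB cleavage with DDQ (benzylic hydride abstraction, hydrolysis of the oxocarbenium ion) frees the C8 hydroxyl under neutral conditions that the oxirane ester, the lactone and the olefins should tolerate.

Step 17
Reactants: 27 C8 alcohol
Product: 28 the C8 acetate (6S,7S,8S,9S), i.e. the 4,5-alkene precursor of the target
Conditions: Ac2O, pyridine, DMAP (cat.), CH2Cl2, 0 °C to rt
Reagents that add atoms: acetic anhydride, CC(=O)OC(C)=O
Why: DMAP-catalysed acylation installs the C8 acetate; with C9 already esterified there is no regiochemical question.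

Step 18
Reactants: 28 C8 acetate
Product: 29 the target, CNP0159450.1 (4R,5S,6R,7R,8S,9S, glycidate 2R)
Conditions: mCPBA, CH2Cl2, 0 °C
Reagents that add atoms: mCPBA, OOC(=O)c1cccc(Cl)c1
Why: Prilezhaev epoxidation should attack only the electron-rich trisubstituted C4=C5 bond (enoate and α-methylene lactone are electron-poor); with H-6 held in the olefin plane by A(1,3) strain the peracid should approach syn to the lactone oxygen and anti to C7, which gives the 4R,5S oxirane.

**Compound list**

1 | neryl acetate, (2Z)-3,7-dimethylocta-2,6-dien-1-yl acetate | CC(C)=CCC/C(C)=C\COC(C)=O | starting material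
2 | 6,7-epoxyneryl acetate (racemic oxirane) | CC1(C)OC1CC/C(C)=C\COC(C)=O | intermediate
3 | (2Z)-6,7-dihydroxy-3,7-dimethyloct-2-en-1-yl acetate (glycol, not isolated) | CC(C)(O)C(O)CC/C(C)=C\COC(C)=O | intermediate
4 | (2Z)-3-methyl-6-oxohex-2-en-1-yl acetate | O=CCC/C(C)=C\COC(C)=O | intermediate
5 | (2Z)-3-methylhept-2-en-6-yn-1-yl acetate (not isolated) | C#CCC/C(C)=C\COC(C)=O | intermediate
6 | (2Z)-3-methylhept-2-en-6-yn-1-ol | C#CCC/C(C)=C\CO | intermediate
7 | (2Z)-3-methylhept-2-en-6-ynal | C#CCC/C(C)=C\C=O | intermediate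
8 | (5Z)-5-methylocta-5,7-dien-1-yne | C#CCC/C(C)=C\C=C | intermediate
9 | (2S)-but-3-ene-1,2-diol | C=C[C@H](O)CO | starting material
10 | (4S)-2-(4-methoxyphenyl)-4-vinyl-1,3-dioxolane (acetal epimers) | C=C[C@H]1COC(c2ccc(OC)cc2)O1 | intermediate
11 | (2S)-2-[(4-methoxybenzyl)oxy]but-3-en-1-ol | C=C[C@H](OCc1ccc(OC)cc1)CO | intermediate
12 | (2S)-2-[(4-methoxybenzyl)oxy]but-3-enal | C=C[C@H](OCc1ccc(OC)cc1)C=O | intermediate
13 | [(5Z)-5-methylocta-5,7-dien-1-yn-1-yl]lithium (not isolated) | [Li]C#CCC/C(C)=C\C=C | intermediate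
14 | bromo[(5Z)-5-methylocta-5,7-dien-1-yn-1-yl]zinc (not isolated) | Br[Zn]C#CCC/C(C)=C\C=C | intermediate
15 | (3Z,9S,10S)-10-[(4-methoxybenzyl)oxy]-4-methyldodeca-1,3,11-trien-7-yn-9-ol | C=C[C@H](OCc1ccc(OC)cc1)[C@@H](O)C#CCC/C(C)=C\C=C | intermediate
16 | (3Z,7E,9R,10S)-10-[(4-methoxybenzyl)oxy]-4-methyl-8-(tributylstannyl)dodeca-1,3,7,11-tetraen-9-ol (not isolated) | C=C[C@H](OCc1ccc(OC)cc1)[C@@H](O)/C([Sn](CCCC)(CCCC)CCCC)=C\CC/C(C)=C\C=C | intermediate
17 | (3Z,7E,9R,10S)-8-iodo-10-[(4-methoxybenzyl)oxy]-4-methyldodeca-1,3,7,11-tetraen-9-ol | C=C[C@H](OCc1ccc(OC)cc1)[C@@H](O)/C(I)=C\CC/C(C)=C\C=C | intermediate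
18 | methyl (2E,6Z)-2-{(1S,2S)-1-hydroxy-2-[(4-methoxybenzyl)oxy]but-3-en-1-yl}-6-methylnona-2,6,8-trienoate | C=C[C@H](OCc1ccc(OC)cc1)[C@@H](O)/C(C(=O)OC)=C\CC/C(C)=C\C=C | intermediate
19 | methyl (1E,5Z,7Z,9S,10S)-10-hydroxy-9-[(4-methoxybenzyl)oxy]-5-methylcyclodeca-1,5,7-triene-1-carboxylate | C/C1=C/C=C\[C@H](OCc2ccc(OC)cc2)[C@@H](O)/C(C(=O)OC)=C\CC1 | intermediate
20 | 2-bromoprop-2-enoic acid | C=C(Br)C(=O)O | starting material
21 | methyl (6S,7S,8S,9S)-9-hydroxy-8-[(4-methoxybenzyl)oxy]germacra-1(10),4,11(13)-trien-12,6-olid-14-oate, cis-fused lactone | C/C1=C/[C@@H]2OC(=O)C(=C)[C@@H]2[C@H](OCc3ccc(OC)cc3)[C@@H](O)/C(C(=O)OC)=C\CC1 | intermediate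
22 | (S)-2-methylglycidol, [(2S)-2-methyloxiran-2-yl]methanol | OC[C@@]1(C)CO1 | starting material
23 | (2R)-2-methyloxirane-2-carbaldehyde (not isolated) | O=C[C@@]1(C)CO1 | intermediate
24 | (2R)-2-methyloxirane-2-carboxylic acid | OC(=O)[C@@]1(C)CO1 | intermediate
25 | (2R)-2-methyloxirane-2-carboxylic 2,4,6-trichlorobenzoic anhydride (not isolated) | O=C(OC(=O)[C@@]1(C)CO1)c1c(Cl)cc(Cl)cc1Cl | intermediate
26 | 9-O-[(2R)-2-methyloxirane-2-carbonyl] derivative of 21 (6S,7S,8S,9S) | C/C1=C/[C@@H]2OC(=O)C(=C)[C@@H]2[C@H](OCc3ccc(OC)cc3)[C@@H](OC(=O)[C@@]3(C)CO3)/C(C(=O)OC)=C\CC1 | intermediate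
27 | 8-hydroxy 9-glycidate lactone (6S,7R,8S,9S) | C/C1=C/[C@@H]2OC(=O)C(=C)[C@@H]2[C@H](O)[C@@H](OC(=O)[C@@]3(C)CO3)/C(C(=O)OC)=C\CC1 | intermediate
28 | 8-acetoxy 9-glycidate lactone, 4,5-alkene (6S,7S,8S,9S) | C/C1=C/[C@@H]2OC(=O)C(=C)[C@@H]2[C@H](OC(C)=O)[C@@H](OC(=O)[C@@]3(C)CO3)/C(C(=O)OC)=C\CC1 | intermediate
29 | CNP0159450.1 (4R,5S,6R,7R,8S,9S, glycidate 2R) | C=C1C(=O)O[C@@H]2[C@H]1[C@H](OC(C)=O)[C@@H](OC(=O)[C@@]1(C)CO1)/C(C(=O)OC)=C\CC[C@@]1(C)O[C@@H]21 | target

**Totals**

Total step count: 18. Longest linear sequence: 14 steps (1–5, 9–13, 15–18).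

**Steps most likely to fail**

Step 13 (proposed new method). What may go wrong: vinyl-palladium insertion on the undesired face of C6=C7, or outer-sphere (anti) C–O bond formation, giving the 7-epi or trans-fused lactone; Heck-type self-reaction of the bromoacrylic acid; capture of the allyl terminus by the C9 hydroxyl. Fallback with known chemistry, setting out from 19 and returning at 21: Mn(III)-based oxidative radical lactone annulation of the conjugated diene with potassium methyl malonate (Mn(OAc)3·2H2O, Cu(OAc)2, AcOH, 50 °C) should give the α-methoxycarbonyl lactone F1, the malonyl radical adding at C7 and the carboxylic acid closing on the oxidised allyl at C6. Selective saponification of the malonate-type ester (LiOH, THF/H2O, 0 °C) should give the lactone acid F2. Decarboxylative Mannich methylenation (aqueous HCHO, Et2NH; then NaOAc/AcOH, 70 °C) should give 21.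

Step 12. What may go wrong: intermolecular metathesis (oligomerisation) outrunning ten-membered ring closure, or metathesis through the internal C4=C5 bond with loss of the diene. Fallback, setting out from 11 and returning at 19: the (Z,Z)-diene is built in the open chain by stereospecific coupling and the ring is closed at C9–C10 instead.
- Silylation (TBDPSCl, imidazole) should give the silyl ether F3; ozonolysis (O3, CH2Cl2, −78 °C; PPh3) the aldehyde F4; Stork–Zhao olefination (Ph3P=CHI, THF/HMPA, −78 °C) the (Z)-vinyl iodide F5.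
- Syn-carbocupration of propyne with the organocopper reagent from 2-(2-bromoethyl)-1,3-dioxolane (Mg; CuBr·SMe2) should give the (Z)-alkenylcopper F6, which is coupled with F5 (ZnBr2, Pd(PPh3)4, Negishi-type, retention at both olefins) to the (Z,Z)-diene acetal F7.
- Acetal hydrolysis (PPTS, acetone/H2O) should give the aldehyde F8; Wittig reaction with Ph3P=C(I)CO2Me the (Z)-α-iodoenoate F9; TBAF/AcOH the alcohol F10; Dess–Martin oxidation the seco aldehyde F11.
- Nozaki–Hiyama–Kishi ring closure (CrCl2, cat. NiCl2, DMSO, high dilution, with a chiral sulfonamide ligand if 9S needs reagent control) should give 19.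

Step 18. What may go wrong: peracid delivery to the undesired face of C4=C5, giving the 4,5-diepimeric oxirane. Fallback, setting out from 28 and returning at 29: NBS in THF/H2O should form the bromonium ion on the face the peracid prefers and water should open it anti at the tertiary C4, giving the bromohydrin F12. Ag2O (DMF, rt) then closes the oxirane with inversion at C5, which places the epoxide oxygen on the opposite face.

**Further compounds**

F1 | step 13 | 11-methoxycarbonyl-11,13-dihydro analogue of 21 (C11 epimers) | C/C1=C/[C@@H]2OC(=O)C(C(=O)OC)[C@@H]2[C@H](OCc3ccc(OC)cc3)[C@@H](O)/C(C(=O)OC)=C\CC1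
F2 | step 13 | 11-carboxy-11,13-dihydro analogue of 21 (C11 epimers) | C/C1=C/[C@@H]2OC(=O)C(C(=O)O)[C@@H]2[C@H](OCc3ccc(OC)cc3)[C@@H](O)/C(C(=O)OC)=C\CC1
F3 | step 12 | tert-butyldiphenylsilyl ether of 11 | C=C[C@H](OCc1ccc(OC)cc1)CO[Si](c1ccccc1)(c1ccccc1)C(C)(C)C
F4 | step 12 | (2R)-3-(tert-butyldiphenylsilyloxy)-2-[(4-methoxybenzyl)oxy]propanal | O=C[C@H](OCc1ccc(OC)cc1)CO[Si](c1ccccc1)(c1ccccc1)C(C)(C)C
F5 | step 12 | (2S,3Z)-4-iodo-2-[(4-methoxybenzyl)oxy]but-3-en-1-yl tert-butyldiphenylsilyl ether | I/C=C\[C@H](OCc1ccc(OC)cc1)CO[Si](c1ccccc1)(c1ccccc1)C(C)(C)C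
F6 | step 12 | (Z)-[4-(1,3-dioxolan-2-yl)-2-methylbut-1-en-1-yl]copper | [Cu]/C=C(C)\CCC1OCCO1
F7 | step 12 | (Z,Z)-diene acetal, 2-[(3Z,5Z,7S)-8-(tert-butyldiphenylsilyloxy)-7-[(4-methoxybenzyl)oxy]-3-methylocta-3,5-dien-1-yl]-1,3-dioxolane | C1(CC/C(C)=C\C=C/[C@H](OCc2ccc(OC)cc2)CO[Si](c2ccccc2)(c2ccccc2)C(C)(C)C)OCCO1
F8 | step 12 | (4Z,6Z,8S)-9-(tert-butyldiphenylsilyloxy)-8-[(4-methoxybenzyl)oxy]-4-methylnona-4,6-dienal | O=CCC/C(C)=C\C=C/[C@H](OCc1ccc(OC)cc1)CO[Si](c1ccccc1)(c1ccccc1)C(C)(C)C
F9 | step 12 | methyl (2Z,6Z,8Z,10S)-11-(tert-butyldiphenylsilyloxy)-2-iodo-10-[(4-methoxybenzyl)oxy]-6-methylundeca-2,6,8-trienoate | COC(=O)/C(I)=C/CC/C(C)=C\C=C/[C@H](OCc1ccc(OC)cc1)CO[Si](c1ccccc1)(c1ccccc1)C(C)(C)C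
F10 | step 12 | methyl (2Z,6Z,8Z,10S)-11-hydroxy-2-iodo-10-[(4-methoxybenzyl)oxy]-6-methylundeca-2,6,8-trienoate | COC(=O)/C(I)=C/CC/C(C)=C\C=C/[C@H](OCc1ccc(OC)cc1)CO
F11 | step 12 | methyl (2Z,6Z,8Z,10S)-2-iodo-10-[(4-methoxybenzyl)oxy]-6-methyl-11-oxoundeca-2,6,8-trienoate | COC(=O)/C(I)=C/CC/C(C)=C\C=C/[C@H](OCc1ccc(OC)cc1)C=O
F12 | step 18 | 5-bromo-4-hydroxy-4,5-dihydro derivative of 28 (bromohydrin, Br and OH anti) | C=C1C(=O)O[C@@H]2[C@H]1[C@H](OC(C)=O)[C@@H](OC(=O)[C@@]1(C)CO1)/C(C(=O)OC)=C\CC[C@@](C)(O)[C@@H]2Br
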